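All runs are calculated from invented constants.

A process chemist asks what Tuesday's flask holds at the time of looking, and whether any option is then worth taking.

| setting | Tuesday's | Wednesday's | flask |
|---|---|---|---|
| starting material | 0.50 M | 0.50 M | 0.50 M |
| partner | 0.75 M | 0.38 M | 0.750 M |
| protic impurity | 0.50 M | 0.50 M | 0.500 M |
| temperature | 20 °C | 15 °C | 20 °C |
| remark | the very flask that is asked about, followed so far | run made earlier |  |
| time |  |  | 4.0 h |

| run | time / min | target / % | starting material / % |
|---|---|---|---|
| Tuesday's | 12.0 | 52.4 | 0 |
| Tuesday's | 20.0 | 52.5 | 0.3 |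
| Tuesday's | 40.0 | 52.7 | 1.1 |
| Tuesday's | 80.0 | 53.0 | 0.5 |
| Tuesday's | 150 | 52.5 | 0.9 |
| Wednesday's | 0.833 | 2.5 | 46.9 |
| Wednesday's | 1.50 | 5.3 | 28.9 |
| Wednesday's | 3.00 | 11.7 | 10.6 |
| Wednesday's | 5.00 | 18.5 | 4.1 |
| Wednesday's | 10.0 | 29.5 | 1.8 |

(standard deviation of a reading: 0.5 percentage points)
- delta: at 4.0 h take out 90 % of the target then present, then wait 2.0 h
- gamma: at 4.0 h add partner, 50.0 % of the amount charged, then wait 2.0 h
- epsilon: at 4.0 h raise the temperature by 20 K, then wait 2.0 h
- eta: change nothing and wait 2.0 h more
* target, in percent of the starting material first charged, at 4.0 h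
* the option that brings most further target ("none" if no option brings more than 2 percentage points) (delta / gamma / epsilon / eta / none)
* target present, with what was taken out counted in, in percent of the starting material first charged, after gamma
* target present, with what was taken out counted in, in percent of the starting material first charged, after epsilon
- target taken out counts as made
- additions bring no volume worth counting

Tuesday's target readings stay flat from 12.0 min to 150 min, so we take their mean, 52.6 %, as our figure for Tuesday's flask. Assuming one partner per target, 0.750 M of partner against 0.50 M of starting material gives 64.9 %; we call this the spare partner S, the share of the charged partner still free at the plateau. Where S falls through zero control crosses over: on this count of one partner per target, starting material is the limiting reagent while S is positive, and partner is once S is negative. In Tuesday's flask S stands at 64.9 %, and the last starting-material reading, 0.9 %, is below the 2 percentage points margin. We therefore read the starting material, at that 0.9 %, as spent and bet, though the readings prove no more, that what did not become target has left for good. Our answer is "none", with gamma and epsilon both staying at 52.6 %.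

The forecast gives 52.6 %, chooses delta, and puts gamma at 64.5 % and epsilon at 38 %, saying “I read the plateau as an equilibrium”. It agrees with us on the present amount and differs on the rest.

The flask gives 52.9 %, best option none, gamma 52.9 % and epsilon 52.9 %.

    starting material + protic impurity → quenched substrate (k = 0.0240 M⁻¹ s⁻¹, Ea = 63.0 kJ mol⁻¹)
    2 starting material → self-condensation product (k = 0.00220 M⁻¹ s⁻¹, Ea = 55.0 kJ mol⁻¹)
    intermediate B ⇌ intermediate C (K = 1.20, k = 8.80 × 10⁻⁴ s⁻¹, Ea = 94.0 kJ mol⁻¹, ΔH = −63.0 kJ mol⁻¹)
    intermediate B → side product A (k = 0.00270 s⁻¹, Ea = 91.0 kJ mol⁻¹)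
    intermediate A → target (k = 0.00640 s⁻¹, Ea = 79.0 kJ mol⁻¹)
    partner + intermediate C → side product B (k = 0.0600 M⁻¹ s⁻¹, Ea = 40.0 kJ mol⁻¹)
    starting material + partner → intermediate A (k = 0.0250 M⁻¹ s⁻¹, Ea = 62.0 kJ mol⁻¹)
    starting material ⇌ intermediate B (K = 2.70, k = 0.00380 s⁻¹, Ea = 85.0 kJ mol⁻¹, ΔH = −3.00 kJ mol⁻¹)
    (constants at 20 °C)

At 240 min Tuesday's flask holds 0 % starting material and 63.2 % of its partner, against a spare partner S of 64.9 %. The neighbouring flask charges 1.2 M of starting material, so it has 0.625 equiv of partner. At Tuesday's plateau share its spare partner is still positive, 15.8 %, which points to starting material running out first. In that neighbouring flask the first charge to run out is starting material, with 20.1 % of the partner left and 46.9 % target.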